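**Retrosynthetic overview**
1. The target (33) comes from 31 (4-O-methyl tetronate, methyl ester) by two deprotections. 31 comes from 29 by one thermal cascade that forms the cyclohexene, the spiro centre and the 13-membered ring together.
2. Enabling feature: the four cyclohexene atoms CH(chain)–CH=C(CO2H)–CH(CH3) are a but-2-ene-1,4-diyl unit, that is, an opened trans-3,4-dialkylcyclobutene-1-carboxylate. The other two ring atoms, the CH2 and the spiro carbon C(O)(C=), are the exocyclic C=CH2 of a 5-methylene tetronate. Inserting that C=C into the C3–C4 σ bond of the four-membered ring (4π opening, then [4+2]) expands it from four to six atoms.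
3. 29 comes from Z-enal 20 and 3-lithio-4-methoxy-5-methylenefuranone 27 (addition, oxidation). The cyclobutene of 20 comes from terminal alkene 11 by keteniminium [2+2], enol triflate formation and Pd carbonylation.
4. 11 comes from meso-2,4-dimethylglutaric anhydride 1 by lipase desymmetrisation (sets both chain centres), butenyl Grignard coupling and Still–Gennari olefination (Z C=C).
5. Ring order: butenolide (bought), then cyclobutane/cyclobutene (steps 8–11), then cyclohexene and macrocycle together (step 17).

Key step: step 17

Assumption: the trisubstituted C=C of the enoyl unit is read from the target SMILES with the acyl carbon and the CH(CH3) carbon cis (Z), and the route builds this geometry.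
Assumption: Pseudomonas fluorescens lipase is taken to act on the CH2O group next to the (S)-configured centre of the meso compounds 2 and 3, so hydrolysis of 3 frees that hydroxyl.
Assumption: 14–20, 28 and 29 are carried as the pair of trans four-ring isomers. The (S,R) isomer is drawn and the (R,S) isomer is also present. Both ring centres become sp2 in step 17 and both isomers give the same diene 30.

**Step 1**
Reactants: 1 meso-2,4-dimethylglutaric anhydride
Product: 2 meso-(2R,4S)-2,4-dimethylpentane-1,5-diol
Conditions: LiAlH4, THF, 0 °C to reflux; Fieser work-up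
Reagents that add atoms: none
Why: Hydride reduction of a cyclic anhydride to the diol leaves both stereocentres untouched, so the meso (syn-dimethyl) relation is kept.

**Step 2**
Reactants: 2 meso-2,4-dimethylpentane-1,5-diol
Product: 3 meso-(2R,4S)-2,4-dimethylpentane-1,5-diyl diacetate
Conditions: Ac2O, pyridine, DMAP (cat.), CH2Cl2, rt
Reagents that add atoms: acetic anhydride, CC(=O)OC(C)=O
Why: Standard DMAP-catalysed acylation of two primary alcohols prepares the substrate for the enzymatic hydrolysis.

**Step 3**
Reactants: 3 meso-2,4-dimethylpentane-1,5-diyl diacetate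
Product: 4 (2R,4S)-5-hydroxy-2,4-dimethylpentyl acetate
Conditions: lipase from Pseudomonas fluorescens (serine hydrolase), pH 7 phosphate buffer, rt
Reagents that add atoms: none
Why: Lipase-catalysed enantiotopos-selective hydrolysis of a meso diacetate frees only the CH2OAc next to the (S)-centre and so fixes both chain stereocentres (syn-1,3-dimethyl) in one operation.

**Step 4**
Reactants: 4 (2R,4S)-5-hydroxy-2,4-dimethylpentyl acetate
Product: 5 (2R,4S)-2,4-dimethyl-5-(tosyloxy)pentyl acetate
Conditions: TsCl, Et3N, DMAP (cat.), CH2Cl2, 0 °C to rt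
Reagents that add atoms: 4-toluenesulfonyl chloride, Cc1ccc(cc1)S(=O)(=O)Cl
Why: Sulfonylation of the free primary alcohol activates this terminus for C–C coupling without touching a stereocentre.

**Step 5**
Reactants: 5 (2R,4S)-2,4-dimethyl-5-(tosyloxy)pentyl acetate; 6 but-3-en-1-ylmagnesium bromide
Product: 7 (2R,4R)-2,4-dimethylnon-8-en-1-ol
Conditions: 6 (3.5 equiv), Li2CuCl4 (5 mol %), THF, –78 °C to rt; aq NH4Cl
Reagents that add atoms: none
Why: Copper-catalysed sp3–sp3 Grignard–tosylate coupling (Kochi/Fouquet–Schlosser type) extends the chain, and the excess Grignard reagent removes the acetate by double addition, so the free alcohol is obtained directly.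

**Step 6**
Reactants: 7 (2R,4R)-2,4-dimethylnon-8-en-1-ol
Product: 8 (2R,4R)-2,4-dimethylnon-8-enal
Conditions: TEMPO (cat.), PhI(OAc)2, CH2Cl2, rt
Reagents that add atoms: none
Why: Oxoammonium (TEMPO) oxidation stops at the aldehyde and is non-basic, so the α-stereocentre should not epimerise and the alkene is inert.

**Step 7**
Reactants: 8 (2R,4R)-2,4-dimethylnon-8-enal; 9 ethyl 2-[bis(2,2,2-trifluoroethoxy)phosphoryl]propanoate
Product: 11 ethyl (2Z,4R,6R)-2,4,6-trimethylundeca-2,10-dienoate, via potassium phosphonate carbanion 10 (not isolated)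
Conditions: KHMDS, 18-crown-6, THF, –78 °C; then 8
Reagents that add atoms: none
Why: In the Still–Gennari variant of the Horner–Wadsworth–Emmons reaction, fast irreversible collapse of the kinetic adduct of the electron-poor phosphonate should give the Z trisubstituted enoate (ester carbon cis to CH(CH3)).

**Step 8**
Reactants: 11 ethyl (2Z,4R,6R)-2,4,6-trimethylundeca-2,10-dienoate; 12 N,N-dimethylpropanamide
Product: 15 ethyl (2Z,4R,6R)-2,4,6-trimethyl-9-[(1S,2R)-2-methyl-3-oxocyclobutyl]non-2-enoate (trans), via keteniminium triflate 13 (not isolated), via cyclobutaniminium triflate 14 (not isolated)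
Conditions: 12, Tf2O, 2,4,6-collidine, ClCH2CH2Cl, reflux; then H2O–CH2Cl2, reflux; then DBU (cat.), CH2Cl2, rt
Reagents that add atoms: water, O
Why: In the Ghosez keteniminium–alkene [2+2] cycloaddition the electrophilic central carbon binds the terminal CH2 (2-methyl-3-alkyl regiochemistry), the electron-poor enoate C=C is inert, the α-centre equilibrates to the trans ring, and the sense relative to the chain is neither controlled nor needed.

**Step 9**
Reactants: 15 trans-2-methyl-3-alkylcyclobutanone
Product: 17 ethyl (2Z,4R,6R)-2,4,6-trimethyl-9-[(1S,4R)-4-methyl-3-(triflyloxy)cyclobut-2-en-1-yl]non-2-enoate, via potassium enolate 16 (not isolated)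
Conditions: KHMDS (1.05 equiv), THF, –78 °C; then PhNTf2, –78 to 0 °C
Reagents that add atoms: N-phenylbis(trifluoromethanesulfonimide), O=S(=O)(N(c1ccccc1)S(=O)(=O)C(F)(F)F)C(F)(F)F
Why: Kinetic deprotonation at the less hindered ring CH2 (the ketone is far more acidic than the enoate) followed by O-triflation places the C=C away from the CH(CH3) centre, so the trans relation is kept.

**Step 10**
Reactants: 17 cyclobutenyl triflate ethyl enoate
Product: 18 (3S,4R)-3-[(4R,6R,7Z)-9-hydroxy-4,6,8-trimethylnon-7-en-1-yl]-4-methylcyclobut-1-en-1-yl triflate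
Conditions: DIBAL-H (2.3 equiv), CH2Cl2, –78 °C; Rochelle salt
Reagents that add atoms: none
Why: DIBAL-H 1,2-reduction of the enoate to the Z-allylic alcohol is run before the second ester exists, so no ester differentiation is needed, and the vinyl triflate is inert at –78 °C.

**Step 11**
Reactants: 18 cyclobutenyl triflate allylic alcohol
Product: 19 methyl (3S,4R)-3-[(4R,6R,7Z)-9-hydroxy-4,6,8-trimethylnon-7-en-1-yl]-4-methylcyclobut-1-ene-1-carboxylate
Conditions: Pd(OAc)2 (5 mol %), dppp, Et3N, CO (1 atm), MeOH–DMF, rt to 40 °C
Reagents that add atoms: carbon monoxide, [C-]#[O+]; methanol, CO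
Why: Palladium-catalysed alkoxycarbonylation of an enol triflate (oxidative addition, CO insertion, methanolysis) installs the future carboxyl carbon on the sp2 ring carbon well below the ring-opening temperature.

**Step 12**
Reactants: 19 cyclobutene ester allylic alcohol
Product: 20 methyl (3S,4R)-4-methyl-3-[(4R,6R,7Z)-4,6,8-trimethyl-9-oxonon-7-en-1-yl]cyclobut-1-ene-1-carboxylate
Conditions: TEMPO (cat.), PhI(OAc)2, CH2Cl2, 0 °C
Reagents that add atoms: none
Why: TEMPO/PhI(OAc)2 oxidation of a Z-allylic alcohol is neutral and is known to keep Z geometry in such enals.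

**Step 13**
Reactants: 21 4-methoxyfuran-2(5H)-one (methyl tetronate); 22 N,N-dimethylmethyleneiminium iodide (Eschenmoser's salt)
Product: 24 (±)-5-[(dimethylamino)methyl]-4-methoxyfuran-2(5H)-one, via lithium 4-methoxyfuran-2-olate 23 (not isolated)
Conditions: LDA, THF, –78 °C; then 22, –78 °C to rt
Reagents that add atoms: none
Why: γ-Deprotonation of the butenolide gives the aromatic furanolate, which undergoes Mannich-type aminomethylation at C5; the new centre is lost in the next step.

**Step 14**
Reactants: 24 5-[(dimethylamino)methyl]-4-methoxyfuran-2(5H)-one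
Product: 26 4-methoxy-5-methylidenefuran-2(5H)-one, via trimethylammonium iodide 25 (not isolated)
Conditions: MeI, CH2Cl2, rt; then aq NaHCO3, rt
Reagents that add atoms: none
Why: Quaternisation followed by E1cB (Hofmann-type) elimination through the acidic C5–H gives the exocyclic methylene.

**Step 15**
Reactants: 26 4-methoxy-5-methylidenefuran-2(5H)-one; 20 Z-enal
Product: 28 methyl (3S,4R)-3-[(4R,6R,7Z)-9-hydroxy-9-(4-methoxy-5-methylidene-2-oxo-2,5-dihydrofuran-3-yl)-4,6,8-trimethylnon-7-en-1-yl]-4-methylcyclobut-1-ene-1-carboxylate (both carbinol epimers), via 3-lithio-4-methoxy-5-methylidenefuran-2(5H)-one 27 (not isolated)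
Conditions: LDA, THF, –78 °C; then 20, –78 °C; AcOH quench
Reagents that add atoms: none
Why: Vinylic C3-lithiation of a 4-alkoxy-5-ylidene butenolide (no C5–H left, carbanion flanked by OCH3 and C=O) and 1,2-addition to the aldehyde, which reacts far faster than the ester; the carbinol centre is erased in step 16.

**Step 16**
Reactants: 28 bis-allylic carbinol
Product: 29 methyl (3S,4R)-3-[(4R,6R,7Z)-9-(4-methoxy-5-methylidene-2-oxo-2,5-dihydrofuran-3-yl)-4,6,8-trimethyl-9-oxonon-7-en-1-yl]-4-methylcyclobut-1-ene-1-carboxylate
Conditions: Dess–Martin periodinane, pyridine, CH2Cl2, 0 °C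
Reagents that add atoms: none
Why: Dess–Martin oxidation of a doubly allylic alcohol under buffered, non-nucleophilic conditions should keep the Z-enone and the methylene tetronate intact.

**Step 17**
Reactants: 29 3-(Z-enoyl)-5-methylene tetronate with pendant trans-cyclobutene ester
Product: 31 O-methyl derivative of the target's methyl ester (spiro cyclohexene–tetronate in the 13-membered ring, configuration as in the target), via tetraene 30 (not isolated)
Conditions: PhCl (0.5 mM), BHT (cat.), 130 °C, Ar, base-washed glass
Reagents that add atoms: none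
Why: Heating opens the cyclobutene by thermal conrotatory 4π electrocyclic ring opening, and because the ring is trans-3,4-dialkylated both alkyl groups rotate outward (torquoselectivity), so both trans isomers of 29 give only diene 30, with the chain on an E C=C and the CH3 cis to CO2CH3. The exocyclic C=CH2 of the methylene tetronate then adds to 30 in an intramolecular Diels–Alder reaction, so in sum the CH2 and the O-bearing carbon are inserted into the former C3–C4 σ bond of the four-membered ring (ring expansion 4 → 6); the closest known reaction types are the cyclobutene or benzocyclobutene opening/IMDA tandem and the macrocyclising IMDA of 3-acyl-5-methylene tetronates. The cyclohexene closes by suprafacial [4+2] addition, and the 13-membered ring closes in the same event as the bridge of a type 1 IMDA (eleven-atom tether from the diene terminus to the dienophile carbon that binds it). The cis relation of chain and ring CH3 follows from the two outward groups of 30, the spiro centre from the transition state with the C(OCH3)=C(acyl) arm endo and the ring oxygen exo, and the absolute sense from the two chain centres, since A(1,3) strain at the allylic CH(CH3) next to the Z-enone and the syn-pentane-free conformation of the syn-1,3-dimethyl segment should leave one diene face open. Regiochemistry is secured twice (by the tether and by the para rule for a 2-carbomethoxy diene), chemoselectivity over the trisubstituted enone C=C by the much higher reactivity of the 1,1-disubstituted captodative C=CH2, and diene dimerisation is suppressed by its slow release at high dilution.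

**Step 18**
Reactants: 31 O-methyl derivative of the target's methyl ester
Product: 32 methyl ester of the target (free 3-acyl tetronic acid)
Conditions: LiCl, DMSO, 60 °C; dilute HCl work-up
Reagents that add atoms: none
Why: SN2 O-demethylation of the doubly vinylogous methyl ester by chloride is driven by the stabilised 3-acyl tetronate leaving group, whereas the ordinary methyl ester is not cleaved at this temperature.

**Step 19**
Reactants: 32 methyl ester of the target
Product: 33 target
Conditions: LiOH, THF–MeOH–H2O, 40 °C; then 1 M HCl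
Reagents that add atoms: lithium hydroxide, [Li+].[OH-]
Why: In this ester saponification (BAc2) the tetronic acid is present as its delocalised anion, which shields the lactone and the enone from hydroxide, and no stereocentre carries a proton acidic enough to epimerise.

**Compound list**
1 | meso-(cis)-2,4-dimethylglutaric anhydride | C[C@H]1C[C@@H](C)C(=O)OC1=O | starting material
2 | meso-(2R,4S)-2,4-dimethylpentane-1,5-diol | OC[C@H](C)C[C@H](C)CO | intermediate
3 | meso-(2R,4S)-2,4-dimethylpentane-1,5-diyl diacetate | CC(=O)OC[C@H](C)C[C@H](C)COC(C)=O | intermediate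
4 | (2R,4S)-5-hydroxy-2,4-dimethylpentyl acetate | CC(=O)OC[C@H](C)C[C@H](C)CO | intermediate
5 | (2R,4S)-2,4-dimethyl-5-(tosyloxy)pentyl acetate | CC(=O)OC[C@H](C)C[C@H](C)COS(=O)(=O)c1ccc(C)cc1 | intermediate
6 | but-3-en-1-ylmagnesium bromide | C=CCC[Mg]Br | starting material
7 | (2R,4R)-2,4-dimethylnon-8-en-1-ol | OC[C@H](C)C[C@H](C)CCCC=C | intermediate
8 | (2R,4R)-2,4-dimethylnon-8-enal | O=C[C@H](C)C[C@H](C)CCCC=C | intermediate
9 | ethyl 2-[bis(2,2,2-trifluoroethoxy)phosphoryl]propanoate | CCOC(=O)C(C)P(=O)(OCC(F)(F)F)OCC(F)(F)F | starting material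
10 | potassium salt of the carbanion of 9 | CCOC(=O)[C-](C)P(=O)(OCC(F)(F)F)OCC(F)(F)F.[K+] | intermediate
11 | ethyl (2Z,4R,6R)-2,4,6-trimethylundeca-2,10-dienoate | CCOC(=O)/C(C)=C\[C@H](C)C[C@H](C)CCCC=C | intermediate
12 | N,N-dimethylpropanamide | CCC(=O)N(C)C | starting material
13 | N,N-dimethylprop-1-en-1-ylideneammonium triflate (keteniminium salt) | CC=C=[N+](C)C.[O-]S(=O)(=O)C(F)(F)F | intermediate
14 | trans-cyclobutaniminium triflate from 11 and 13 | CCOC(=O)/C(C)=C\[C@H](C)C[C@H](C)CCC[C@H]1CC(=[N+](C)C)[C@@H]1C.[O-]S(=O)(=O)C(F)(F)F | intermediate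
15 | ethyl (2Z,4R,6R)-2,4,6-trimethyl-9-[(1S,2R)-2-methyl-3-oxocyclobutyl]non-2-enoate | CCOC(=O)/C(C)=C\[C@H](C)C[C@H](C)CCC[C@H]1CC(=O)[C@@H]1C | intermediate
16 | potassium enolate of 15 (towards ring CH2) | CCOC(=O)/C(C)=C\[C@H](C)C[C@H](C)CCC[C@H]1C=C([O-])[C@@H]1C.[K+] | intermediate
17 | ethyl (2Z,4R,6R)-2,4,6-trimethyl-9-[(1S,4R)-4-methyl-3-(triflyloxy)cyclobut-2-en-1-yl]non-2-enoate | CCOC(=O)/C(C)=C\[C@H](C)C[C@H](C)CCC[C@H]1C=C(OS(=O)(=O)C(F)(F)F)[C@@H]1C | intermediate
18 | (3S,4R)-3-[(4R,6R,7Z)-9-hydroxy-4,6,8-trimethylnon-7-en-1-yl]-4-methylcyclobut-1-en-1-yl triflate | OC/C(C)=C\[C@H](C)C[C@H](C)CCC[C@H]1C=C(OS(=O)(=O)C(F)(F)F)[C@@H]1C | intermediate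
19 | methyl (3S,4R)-3-[(4R,6R,7Z)-9-hydroxy-4,6,8-trimethylnon-7-en-1-yl]-4-methylcyclobut-1-ene-1-carboxylate | OC/C(C)=C\[C@H](C)C[C@H](C)CCC[C@H]1C=C(C(=O)OC)[C@@H]1C | intermediate
20 | methyl (3S,4R)-4-methyl-3-[(4R,6R,7Z)-4,6,8-trimethyl-9-oxonon-7-en-1-yl]cyclobut-1-ene-1-carboxylate | O=C/C(C)=C\[C@H](C)C[C@H](C)CCC[C@H]1C=C(C(=O)OC)[C@@H]1C | intermediate
21 | 4-methoxyfuran-2(5H)-one (methyl tetronate) | COC1=CC(=O)OC1 | starting material
22 | N,N-dimethylmethyleneiminium iodide (Eschenmoser's salt) | C=[N+](C)C.[I-] | starting material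
23 | lithium 4-methoxyfuran-2-olate | [Li+].[O-]c1cc(OC)co1 | intermediate
24 | (±)-5-[(dimethylamino)methyl]-4-methoxyfuran-2(5H)-one | COC1=CC(=O)OC1CN(C)C | intermediate
25 | (±)-(3-methoxy-5-oxo-2,5-dihydrofuran-2-yl)-N,N,N-trimethylmethanaminium iodide | COC1=CC(=O)OC1C[N+](C)(C)C.[I-] | intermediate
26 | 4-methoxy-5-methylidenefuran-2(5H)-one | COC1=CC(=O)OC1=C | intermediate
27 | 3-lithio-4-methoxy-5-methylidenefuran-2(5H)-one | COC1=C([Li])C(=O)OC1=C | intermediate
28 | carbinol from 27 and 20 (both carbinol epimers) | COC1=C(C(O)/C(C)=C\[C@H](C)C[C@H](C)CCC[C@H]2C=C(C(=O)OC)[C@@H]2C)C(=O)OC1=C | intermediate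
29 | 3-(Z-enoyl)-4-methoxy-5-methylidene tetronate with trans-cyclobutene ester (precursor of the key step) | COC1=C(C(=O)/C(C)=C\[C@H](C)C[C@H](C)CCC[C@H]2C=C(C(=O)OC)[C@@H]2C)C(=O)OC1=C | intermediate
30 | methyl (2Z,3E,8R,10R,11Z)-2-ethylidene-13-(4-methoxy-5-methylidene-2-oxo-2,5-dihydrofuran-3-yl)-8,10,12-trimethyl-13-oxotrideca-3,11-dienoate | COC1=C(C(=O)/C(C)=C\[C@H](C)C[C@H](C)CCC/C=C/C(C(=O)OC)=C/C)C(=O)OC1=C | intermediate
31 | O-methyl derivative of the target's methyl ester | CC1=C/[C@H](C)C[C@H](C)CCC[C@H]2C=C(C(=O)OC)[C@@H](C)C[C@]23OC(=O)C(C\1=O)=C3OC | intermediate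
32 | methyl ester of the target | CC1=C/[C@H](C)C[C@H](C)CCC[C@H]2C=C(C(=O)OC)[C@@H](C)C[C@]23OC(=O)\C(=C\1O)C3=O | intermediate
33 | target | CC1=C/[C@H](C)C[C@H](C)CCC[C@H]2C=C(C(=O)O)[C@@H](C)C[C@]23OC(=O)\C(=C\1O)C3=O | target

**Total step count:** 19. **Longest linear sequence:** 17 (steps 1–12 and 15–19).

**Steps most likely to fail**

Step 17. The electrocyclic opening needs about 130 °C.
- At this temperature the Z-enone may tautomerise through a 1,5-hydrogen shift to a dienol, which would erode the alkene geometry and the allylic configuration.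
- The doubly activated methylene tetronate may oligomerise.
- Facial selection by the remote chain centres may be incomplete.

The fallback separates the two pericyclic events, so that only a robust compound sees the high temperature. It sets out from 19 and comes back at 30.
- 19 is heated alone (PhCl, dilute, BHT, 130 °C) to give the ring-opened diene alcohol F1.
- TEMPO/PhI(OAc)2 oxidation gives the dienal F2.
- Addition of 27 gives the carbinol F3.
- Dess–Martin oxidation gives 30, which can then cyclise to 31 at the lowest temperature the cycloaddition itself needs (rt to 80 °C).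

Step 8. The monosubstituted keteniminium ion may add only sluggishly to an unactivated terminal alkene used as the limiting component, and it may be consumed by self-condensation. The fallback builds the ring with a ketene and adds the methyl group afterwards. It sets out from 11 and comes back at 15.
- Dichloroketene (Cl3CCOCl, Zn–Cu, Et2O) adds to the terminal alkene to give the dichlorocyclobutanone F4.
- Zn/AcOH dechlorination gives the 3-substituted cyclobutanone F5, whose two α-positions are equivalent.
- LDA/MeI alkylation anti to the 3-substituent gives trans-15.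

Step 15. During lithiation, the amide base may add to the exocyclic methylene, 26 may oligomerise anionically, or the vinyllithium may decay before it meets the aldehyde. The fallback avoids strong base. It sets out from 26 and comes back at 28.
- Electrophilic iodination at C3 (N-iodosuccinimide, cat. TFA, MeCN) gives the 3-iodo-4-methoxy-5-methylidenefuranone F6.
- F6 is coupled with 20 under Nozaki–Hiyama–Kishi conditions (CrCl2, cat. NiCl2, DMF–THF, rt), which tolerate the ester, to give 28.

**Further compounds**
F1 | step 17 | methyl (2Z,3E,8R,10R,11Z)-2-ethylidene-13-hydroxy-8,10,12-trimethyltrideca-3,11-dienoate | OC/C(C)=C\[C@H](C)C[C@H](C)CCC/C=C/C(C(=O)OC)=C/C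
F2 | step 17 | methyl (2Z,3E,8R,10R,11Z)-2-ethylidene-8,10,12-trimethyl-13-oxotrideca-3,11-dienoate | O=C/C(C)=C\[C@H](C)C[C@H](C)CCC/C=C/C(C(=O)OC)=C/C
F3 | step 17 | carbinol from 27 and F2 (both carbinol epimers) | COC1=C(C(O)/C(C)=C\[C@H](C)C[C@H](C)CCC/C=C/C(C(=O)OC)=C/C)C(=O)OC1=C
F4 | step 8 | ethyl (2Z,4R,6R)-9-(2,2-dichloro-3-oxocyclobutyl)-2,4,6-trimethylnon-2-enoate (both ring epimers) | CCOC(=O)/C(C)=C\[C@H](C)C[C@H](C)CCCC1CC(=O)C1(Cl)Cl
F5 | step 8 | ethyl (2Z,4R,6R)-2,4,6-trimethyl-9-(3-oxocyclobutyl)non-2-enoate | CCOC(=O)/C(C)=C\[C@H](C)C[C@H](C)CCCC1CC(=O)C1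
F6 | step 15 | 3-iodo-4-methoxy-5-methylidenefuran-2(5H)-one | COC1=C(I)C(=O)OC1=C
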